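**Strategy.** Ring C of the target is a pyran in which O1–C2 and C3–C4 flank the C2–C3 unit, with C4 benzylic, attached to ring A ortho to O1, and the substituents 2,3-trans/3,4-trans. This maps onto an oxa-[4+2] union of a ring A o-quinone methide (O1=C8a–C4a=C4) with an (E)-styrylboronate (C2=C3). One operation forms C3–C4 and O1–C2, closes ring C and sets C2, C3 and C4; boron at C3 is later exchanged for hydroxyl with retention. The precursor is a racemic o-hydroxybenzhydrol carrying the bromoresorcinol ring on the carbinol carbon, silylated everywhere except the ring A phenol; the bromide later becomes the styryl arm.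

Key step: step 7

**Remarks before the steps**

- Abbreviations: TIPS = triisopropylsilyl, TBS = tert-butyldimethylsilyl, Bpin = 4,4,5,5-tetramethyl-1,3,2-dioxaborolan-2-yl.
- The enantiomer of the phosphoric acid is chosen to give the (2S,3S,4S)-boronate 13; the sense of induction is checked in the first run.
- Target configuration: (2R,3S,4S), i.e. 2-aryl and 4-aryl cis to each other and both trans to the 3-hydroxyl.
- Precursor design: all oxygens that pass through the Grignard, acid and perborate steps carry TIPS groups, for three reasons.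
  - The bulk suppresses silyl migration from the ortho-silyloxy group to the neighbouring carbinol alkoxide or to the arylmagnesium carbon.
  - TIPS aryl ethers resist mild aqueous base.
  - The groups shield the electron-rich ring positions against Friedel–Crafts self-condensation of the quinone methide.
- The catechol, which meets only the Heck step, carries TBS groups.
- Only the ring A phenol is free, so only one quinone methide can form.

**Route**

Step 1
Reactants: 1 5-bromoresorcinol
Product: 2 1-bromo-3,5-bis(triisopropylsilyloxy)benzene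
Conditions: TIPSCl (2.3 equiv), imidazole, DMF, rt
Reagents that add atoms: chlorotriisopropylsilane, CC(C)[Si](Cl)(C(C)C)C(C)C
Why: Imidazole-promoted O-silylation of both phenols (silyl ether formation) should proceed cleanly on an unhindered resorcinol.

Step 2
Reactants: 2 1-bromo-3,5-bis(triisopropylsilyloxy)benzene
Product: 3 1-bromo-2-iodo-3,5-bis(triisopropylsilyloxy)benzene
Conditions: NIS (1.1 equiv), TFA (cat.), MeCN/CH2Cl2, rt, dark
Reagents that add atoms: N-iodosuccinimide, O=C1CCC(=O)N1I
Why: Electrophilic aromatic iodination should occur at C2 (equivalent to C6), which is ortho to one silyloxy group and para to the other, because C4 between the two bulky silyloxy groups is sterically blocked.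

Step 3
Reactants: 4 2,4-dihydroxybenzaldehyde
Product: 5 2-hydroxy-4-(triisopropylsilyloxy)benzaldehyde
Conditions: TIPSCl (1.05 equiv), imidazole, CH2Cl2, 0 °C
Reagents that add atoms: chlorotriisopropylsilane, CC(C)[Si](Cl)(C(C)C)C(C)C
Why: Selective mono-silylation should take the 4-hydroxyl, since the 2-hydroxyl is held in a hydrogen bond to the formyl group and is the less nucleophilic of the two.

Step 4
Reactants: 3 1-bromo-2-iodo-3,5-bis(triisopropylsilyloxy)benzene; 5 2-hydroxy-4-(triisopropylsilyloxy)benzaldehyde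
Product: 8 racemic [2-bromo-4,6-bis(triisopropylsilyloxy)phenyl][2-hydroxy-4-(triisopropylsilyloxy)phenyl]methanol, via arylmagnesium chloride 6 (not isolated), via sodium phenoxide 7 (not isolated)
Conditions: 3, i-PrMgCl·LiCl, THF, −30 °C; 5, NaH, THF, 0 °C; add 7 to 6, −30 → 0 °C; aq. NH4Cl
Reagents that add atoms: none
Why: Knochel iodine–magnesium exchange is much faster at C–I than at C–Br and the o-bromoarylmagnesium should not lose MgBrCl to an aryne below 0 °C; it then adds 1,2 to the aldehyde, whose phenol is already the phenoxide so that no Grignard reagent is quenched, and the racemic carbinol centre is erased in step 7.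

Step 5
Reactants: 9 4-hydroxybenzaldehyde
Product: 10 4-(triisopropylsilyloxy)benzaldehyde
Conditions: TIPSCl (1.1 equiv), imidazole, DMF, rt
Reagents that add atoms: chlorotriisopropylsilane, CC(C)[Si](Cl)(C(C)C)C(C)C
Why: Standard imidazole-promoted silylation of a phenol.

Step 6
Reactants: 10 4-(triisopropylsilyloxy)benzaldehyde
Product: 11 (E)-2-[4-(triisopropylsilyloxy)phenyl]ethenylboronic acid pinacol ester
Conditions: CH2(Bpin)2, 2,2,6,6-tetramethylpiperidine, n-BuLi, THF, 0 °C; then 10, −78 °C → rt; aq. NH4Cl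
Reagents that add atoms: bis(4,4,5,5-tetramethyl-1,3,2-dioxaborolan-2-yl)methane, CC1(C)OB(CB2OC(C)(C)C(C)(C)O2)OC1(C)C
Why: Boron–Wittig olefination, in which the lithiated geminal diboronate adds to the aldehyde and the adduct eliminates a borate, should give the E-alkenylboronate.

Step 7
Reactants: 8 racemic [2-bromo-4,6-bis(triisopropylsilyloxy)phenyl][2-hydroxy-4-(triisopropylsilyloxy)phenyl]methanol; 11 (E)-2-[4-(triisopropylsilyloxy)phenyl]ethenylboronic acid pinacol ester
Product: 13 (2S,3S,4S)-4-[2-bromo-4,6-bis(triisopropylsilyloxy)phenyl]-3-(pinacolboryl)-7-(triisopropylsilyloxy)-2-[4-(triisopropylsilyloxy)phenyl]chroman, via o-quinone methide 12 (not isolated)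
Conditions: 3,3'-bis(2,4,6-triisopropylphenyl)-1,1'-binaphthyl-2,2'-diyl hydrogen phosphate (10 mol %, enantiomer giving the (2S,3S,4S)-boronate), 11 (2 equiv), 4 Å MS, PhMe, 0 °C → rt, slow addition of 8
Reagents that add atoms: none
Why: Proposed new method: the chiral phosphoric acid should dehydrate 8 to the hydrogen-bonded o-quinone methide 12, whose C4 is attacked by the boron-bearing carbon of 11 while the 4-silyloxyphenyl group takes up the positive charge building at C2, which the quinone oxygen O1 then captures in a concerted but asynchronous inverse-electron-demand oxa-[4+2] cycloaddition. The closest known reaction type is the chiral Brønsted acid catalysed hetero-Diels–Alder reaction of o-hydroxybenzhydrol-derived o-quinone methides with styrenes and (E)-propenylarenes; an alkenylboronate has not been used as the 2π partner. Ring C is closed by [4+2] cycloaddition, C3–C4 forming ahead of O1–C2 as the six-membered ring closes. C2/C3 trans follows from suprafacial addition to the E alkene, C2/C4 cis from the endo orientation of the 4-silyloxyphenyl group towards the E-configured quinone methide, and the absolute configuration from the chiral phosphate, which stays bound to O1 and blocks one face of the diene. The step needs regioselectivity (the para-oxyaryl group outweighs the weak polarisation by boron), chemoselectivity for cycloaddition over deborylative alkenyl transfer (favoured by the non-exchanging, weakly Lewis acidic pinacol ester) and a single quinone methide (only the ring A phenol is free). The bromide in place of the styryl arm removes an internal alkene that could trap C4, and slow addition of 8 keeps 12 dilute against self-condensation.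

Step 8
Reactants: 13 (2S,3S,4S)-4-[2-bromo-4,6-bis(triisopropylsilyloxy)phenyl]-3-(pinacolboryl)-7-(triisopropylsilyloxy)-2-[4-(triisopropylsilyloxy)phenyl]chroman
Product: 14 (2R,3S,4S)-4-[2-bromo-4,6-bis(triisopropylsilyloxy)phenyl]-7-(triisopropylsilyloxy)-2-[4-(triisopropylsilyloxy)phenyl]chroman-3-ol
Conditions: NaBO3·4H2O, THF/H2O, rt
Reagents that add atoms: sodium perborate tetrahydrate, O.O.O.O.[Na+].[O-]OB=O
Why: Perborate oxidation of the secondary C–B bond proceeds by 1,2-migration of C3 from boron to oxygen with retention, so the 3-hydroxyl should end up trans to both aryl groups; the weakly basic medium should leave TIPS ethers and the aryl bromide untouched (the descriptor at C2 changes only through the priority rules).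

Step 9
Reactants: 15 3,4-dihydroxybenzaldehyde
Product: 16 3,4-bis(tert-butyldimethylsilyloxy)benzaldehyde
Conditions: TBSCl (2.3 equiv), imidazole, DMF, rt
Reagents that add atoms: tert-butylchlorodimethylsilane, CC(C)(C)[Si](C)(C)Cl
Why: Standard bis-silylation of a catechol.

Step 10
Reactants: 16 3,4-bis(tert-butyldimethylsilyloxy)benzaldehyde
Product: 17 3,4-bis(tert-butyldimethylsilyloxy)styrene
Conditions: Ph3PCH3Br, KOt-Bu, THF, 0 °C → rt
Reagents that add atoms: methyltriphenylphosphonium bromide, [Br-].C[P+](c1ccccc1)(c1ccccc1)c1ccccc1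
Why: Wittig methylenation with the preformed non-stabilised ylide should convert the aldehyde to the terminal alkene without touching the silyl ethers.

Step 11
Reactants: 14 (2R,3S,4S)-4-[2-bromo-4,6-bis(triisopropylsilyloxy)phenyl]-7-(triisopropylsilyloxy)-2-[4-(triisopropylsilyloxy)phenyl]chroman-3-ol; 17 3,4-bis(tert-butyldimethylsilyloxy)styrene
Product: 18 (2R,3S,4S)-4-{2-[(E)-2-[3,4-bis(tert-butyldimethylsilyloxy)phenyl]ethenyl]-4,6-bis(triisopropylsilyloxy)phenyl}-7-(triisopropylsilyloxy)-2-[4-(triisopropylsilyloxy)phenyl]chroman-3-ol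
Conditions: Pd(OAc)2 (5 mol %), [HP(t-Bu)3]BF4 (10 mol %), Cy2NMe, 17 (1.5 equiv), dioxane, 80 °C
Reagents that add atoms: none
Why: Mizoroki–Heck reaction: zerovalent palladium, formed in situ from the divalent palladium acetate and carrying the bulky electron-rich phosphine, should insert into the hindered C–Br bond, and syn-carbopalladation of the terminal alkene followed by syn-β-hydride elimination should give the E-stilbene; the amine base spares the silyl ethers and the free 3-hydroxyl.

Step 12
Reactants: 18 (2R,3S,4S)-4-{2-[(E)-2-[3,4-bis(tert-butyldimethylsilyloxy)phenyl]ethenyl]-4,6-bis(triisopropylsilyloxy)phenyl}-7-(triisopropylsilyloxy)-2-[4-(triisopropylsilyloxy)phenyl]chroman-3-ol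
Product: 19 (2R,3S,4S)-4-{2-[(E)-2-(3,4-dihydroxyphenyl)ethenyl]-4,6-dihydroxyphenyl}-2-(4-hydroxyphenyl)chroman-3,7-diol (CNP0170061.1)
Conditions: Et3N·3HF (excess), THF/MeCN, rt → 45 °C, Ar
Reagents that add atoms: none
Why: Fluoride-driven cleavage of all six aryl silyl ethers under buffered, slightly acidic conditions should avoid phenoxide formation, so the catechol is not air-oxidised, C2 is not epimerised and the acid-labile C4–aryl bond is not stressed.

**Compound list**

1 | 5-bromoresorcinol | Oc1cc(O)cc(Br)c1 | starting material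
2 | 1-bromo-3,5-bis(triisopropylsilyloxy)benzene | Brc1cc(O[Si](C(C)C)(C(C)C)C(C)C)cc(O[Si](C(C)C)(C(C)C)C(C)C)c1 | intermediate
3 | 1-bromo-2-iodo-3,5-bis(triisopropylsilyloxy)benzene | Brc1cc(O[Si](C(C)C)(C(C)C)C(C)C)cc(O[Si](C(C)C)(C(C)C)C(C)C)c1I | intermediate
4 | 2,4-dihydroxybenzaldehyde | O=Cc1ccc(O)cc1O | starting material
5 | 2-hydroxy-4-(triisopropylsilyloxy)benzaldehyde | O=Cc1ccc(O[Si](C(C)C)(C(C)C)C(C)C)cc1O | intermediate
6 | [2-bromo-4,6-bis(triisopropylsilyloxy)phenyl]magnesium chloride, lithium chloride adduct | [Li+].[Cl-].Cl[Mg]c1c(Br)cc(O[Si](C(C)C)(C(C)C)C(C)C)cc1O[Si](C(C)C)(C(C)C)C(C)C | intermediate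
7 | sodium 2-formyl-5-(triisopropylsilyloxy)phenoxide | [Na+].[O-]c1cc(O[Si](C(C)C)(C(C)C)C(C)C)ccc1C=O | intermediate
8 | racemic [2-bromo-4,6-bis(triisopropylsilyloxy)phenyl][2-hydroxy-4-(triisopropylsilyloxy)phenyl]methanol | Oc1cc(O[Si](C(C)C)(C(C)C)C(C)C)ccc1C(O)c1c(O[Si](C(C)C)(C(C)C)C(C)C)cc(O[Si](C(C)C)(C(C)C)C(C)C)cc1Br | intermediate
9 | 4-hydroxybenzaldehyde | O=Cc1ccc(O)cc1 | starting material
10 | 4-(triisopropylsilyloxy)benzaldehyde | O=Cc1ccc(O[Si](C(C)C)(C(C)C)C(C)C)cc1 | intermediate
11 | (E)-2-[4-(triisopropylsilyloxy)phenyl]ethenylboronic acid pinacol ester | CC(C)[Si](C(C)C)(C(C)C)Oc1ccc(/C=C/B2OC(C)(C)C(C)(C)O2)cc1 | intermediate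
12 | (E)-6-{[2-bromo-4,6-bis(triisopropylsilyloxy)phenyl]methylidene}-3-(triisopropylsilyloxy)cyclohexa-2,4-dien-1-one (ring A o-quinone methide) | O=C1C=C(O[Si](C(C)C)(C(C)C)C(C)C)C=C/C1=C\c1c(O[Si](C(C)C)(C(C)C)C(C)C)cc(O[Si](C(C)C)(C(C)C)C(C)C)cc1Br | intermediate
13 | (2S,3S,4S)-4-[2-bromo-4,6-bis(triisopropylsilyloxy)phenyl]-3-(pinacolboryl)-7-(triisopropylsilyloxy)-2-[4-(triisopropylsilyloxy)phenyl]chroman (2,3-trans, 3,4-trans) | CC(C)[Si](C(C)C)(C(C)C)Oc1ccc([C@H]2Oc3cc(O[Si](C(C)C)(C(C)C)C(C)C)ccc3[C@@H](c3c(O[Si](C(C)C)(C(C)C)C(C)C)cc(O[Si](C(C)C)(C(C)C)C(C)C)cc3Br)[C@@H]2B4OC(C)(C)C(C)(C)O4)cc1 | intermediate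
14 | (2R,3S,4S)-4-[2-bromo-4,6-bis(triisopropylsilyloxy)phenyl]-7-(triisopropylsilyloxy)-2-[4-(triisopropylsilyloxy)phenyl]chroman-3-ol | CC(C)[Si](C(C)C)(C(C)C)Oc1ccc([C@H]2Oc3cc(O[Si](C(C)C)(C(C)C)C(C)C)ccc3[C@@H](c3c(O[Si](C(C)C)(C(C)C)C(C)C)cc(O[Si](C(C)C)(C(C)C)C(C)C)cc3Br)[C@@H]2O)cc1 | intermediate
15 | 3,4-dihydroxybenzaldehyde | O=Cc1ccc(O)c(O)c1 | starting material
16 | 3,4-bis(tert-butyldimethylsilyloxy)benzaldehyde | O=Cc1ccc(O[Si](C)(C)C(C)(C)C)c(O[Si](C)(C)C(C)(C)C)c1 | intermediate
17 | 3,4-bis(tert-butyldimethylsilyloxy)styrene | C=Cc1ccc(O[Si](C)(C)C(C)(C)C)c(O[Si](C)(C)C(C)(C)C)c1 | intermediate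
18 | (2R,3S,4S)-4-{2-[(E)-2-[3,4-bis(tert-butyldimethylsilyloxy)phenyl]ethenyl]-4,6-bis(triisopropylsilyloxy)phenyl}-7-(triisopropylsilyloxy)-2-[4-(triisopropylsilyloxy)phenyl]chroman-3-ol | CC(C)[Si](C(C)C)(C(C)C)Oc1ccc([C@H]2Oc3cc(O[Si](C(C)C)(C(C)C)C(C)C)ccc3[C@@H](c3c(O[Si](C(C)C)(C(C)C)C(C)C)cc(O[Si](C(C)C)(C(C)C)C(C)C)cc3/C=C/c3ccc(O[Si](C)(C)C(C)(C)C)c(O[Si](C)(C)C(C)(C)C)c3)[C@@H]2O)cc1 | intermediate
19 | (2R,3S,4S)-4-{2-[(E)-2-(3,4-dihydroxyphenyl)ethenyl]-4,6-dihydroxyphenyl}-2-(4-hydroxyphenyl)chroman-3,7-diol | Oc1ccc([C@H]2Oc3cc(O)ccc3[C@@H](c3c(O)cc(O)cc3/C=C/c3ccc(O)c(O)c3)[C@@H]2O)cc1 | target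

**Step count**

Total: 12 steps. Longest linear sequence: 7 steps (steps 1, 2, 4, 7, 8, 11, 12).

**Steps most likely to fail, with fallbacks**

1. Step 7. After C3–C4 bond formation the C2 cation may shed boron instead of closing (alkenyl transfer), the quinone methide may self-condense, or facial selectivity may be poor. The fallback sets out from 8 and returns at 14, using known reaction types.
   - Commercial 4-hydroxybenzonitrile would be silylated (TIPSCl, imidazole) to 4-(triisopropylsilyloxy)benzonitrile F1. Addition of MeMgBr and an Ac2O quench should give the enamide N-{1-[4-(triisopropylsilyloxy)phenyl]ethenyl}acetamide F2.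
   - Chiral phosphoric acid catalysed conjugate addition of F2 to 12 (generated from 8 as in step 7, the acid enantiomer chosen to give 4S) is an established enantioselective reaction class. It should give the cyclic N,O-acetal N-[(4S)-4-[2-bromo-4,6-bis(triisopropylsilyloxy)phenyl]-7-(triisopropylsilyloxy)-2-[4-(triisopropylsilyloxy)phenyl]chroman-2-yl]acetamide F3.
   - Warming F3 with p-toluenesulfonic acid should expel acetamide and give (4S)-4-[2-bromo-4,6-bis(triisopropylsilyloxy)phenyl]-7-(triisopropylsilyloxy)-2-[4-(triisopropylsilyloxy)phenyl]-4H-chromene F4.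
   - Hydroboration with BH3·THF should place boron on C3 from the face opposite the C4 aryl group, giving the 2,3-trans-3,4-trans (2S,3S,4S)-chroman-3-ylborane F5. NaBO3 oxidation with retention then gives 14. Here C4 is set by the catalyst and C2/C3 by the substrate.

2. Step 4. Addition of the doubly ortho-substituted arylmagnesium to the electron-rich phenoxide aldehyde may be slow, letting aryne formation by loss of MgBrCl or proton quench compete. The fallback reverses the polarity of the union; it sets out from 3 (via 6) and returns at 8.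
   - Quenching 6 with the small electrophile DMF should give 2-bromo-4,6-bis(triisopropylsilyloxy)benzaldehyde F6.
   - Commercial 4-bromoresorcinol would be silylated at the hydroxyl remote from bromine (TIPSCl, imidazole) to 2-bromo-5-(triisopropylsilyloxy)phenol F7.
   - n-BuLi (2.1 equiv, THF, −78 °C) should deprotonate the phenol and exchange the bromide to give lithium 2-lithio-5-(triisopropylsilyloxy)phenoxide F8. This unhindered aryllithium should add to F6 and give 8 after NH4Cl work-up.

3. Step 11. Oxidative addition and alkene insertion at the bromide flanked by the bulky chromanyl group may be sluggish, so that hydrodebromination or oligomerisation of the electron-rich styrene takes over. The fallback replaces carbopalladation by cross-coupling with a preformed alkenyl nucleophile; it sets out from 16 and 14 and returns at 18.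
   - Boron–Wittig olefination of 16 (CH2(Bpin)2, lithium 2,2,6,6-tetramethylpiperidide, THF) should give (E)-2-[3,4-bis(tert-butyldimethylsilyloxy)phenyl]ethenylboronic acid pinacol ester F9.
   - Suzuki–Miyaura coupling of F9 with 14 (Pd(OAc)2, 2-dicyclohexylphosphino-2',6'-dimethoxybiphenyl, K3PO4, PhMe/H2O, 70 °C) should give 18. Any partial loss of silyl groups under the basic conditions is harmless because step 12 removes them all.

Further compounds
F1 | step 7 | 4-(triisopropylsilyloxy)benzonitrile | N#Cc1ccc(O[Si](C(C)C)(C(C)C)C(C)C)cc1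
F2 | step 7 | N-{1-[4-(triisopropylsilyloxy)phenyl]ethenyl}acetamide | CC(=O)NC(=C)c1ccc(O[Si](C(C)C)(C(C)C)C(C)C)cc1
F3 | step 7 | N-[(4S)-4-[2-bromo-4,6-bis(triisopropylsilyloxy)phenyl]-7-(triisopropylsilyloxy)-2-[4-(triisopropylsilyloxy)phenyl]chroman-2-yl]acetamide (C2 epimers) | CC(=O)NC1(c2ccc(O[Si](C(C)C)(C(C)C)C(C)C)cc2)C[C@H](c2c(O[Si](C(C)C)(C(C)C)C(C)C)cc(O[Si](C(C)C)(C(C)C)C(C)C)cc2Br)c2ccc(O[Si](C(C)C)(C(C)C)C(C)C)cc2O1
F4 | step 7 | (4S)-4-[2-bromo-4,6-bis(triisopropylsilyloxy)phenyl]-7-(triisopropylsilyloxy)-2-[4-(triisopropylsilyloxy)phenyl]-4H-chromene | CC(C)[Si](C(C)C)(C(C)C)Oc1ccc(C2=C[C@H](c3c(O[Si](C(C)C)(C(C)C)C(C)C)cc(O[Si](C(C)C)(C(C)C)C(C)C)cc3Br)c3ccc(O[Si](C(C)C)(C(C)C)C(C)C)cc3O2)cc1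
F5 | step 7 | (2S,3S,4S)-4-[2-bromo-4,6-bis(triisopropylsilyloxy)phenyl]-7-(triisopropylsilyloxy)-2-[4-(triisopropylsilyloxy)phenyl]chroman-3-ylborane | CC(C)[Si](C(C)C)(C(C)C)Oc1ccc([C@H]2Oc3cc(O[Si](C(C)C)(C(C)C)C(C)C)ccc3[C@@H](c3c(O[Si](C(C)C)(C(C)C)C(C)C)cc(O[Si](C(C)C)(C(C)C)C(C)C)cc3Br)[C@@H]2B)cc1
F6 | step 4 | 2-bromo-4,6-bis(triisopropylsilyloxy)benzaldehyde | O=Cc1c(Br)cc(O[Si](C(C)C)(C(C)C)C(C)C)cc1O[Si](C(C)C)(C(C)C)C(C)C
F7 | step 4 | 2-bromo-5-(triisopropylsilyloxy)phenol | Oc1cc(O[Si](C(C)C)(C(C)C)C(C)C)ccc1Br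
F8 | step 4 | lithium 2-lithio-5-(triisopropylsilyloxy)phenoxide | [Li]Oc1cc(O[Si](C(C)C)(C(C)C)C(C)C)ccc1[Li]
F9 | step 11 | (E)-2-[3,4-bis(tert-butyldimethylsilyloxy)phenyl]ethenylboronic acid pinacol ester | CC(C)(C)[Si](C)(C)Oc1ccc(/C=C/B2OC(C)(C)C(C)(C)O2)cc1O[Si](C)(C)C(C)(C)C
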